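The route builds the meta-phenylene ring D de novo and does not couple onto it. Ring D carries only two substituents, the ether oxygen to catechol ring C and the CH2 of the ethano bridge to catechol ring A, in a 1,3 relation; these map onto O–C4 and C6–CH2 of a 2-pyranone. The precursor is therefore a 4-aryloxy-6-(2-arylethyl)-2-pyranone (9), assembled from triacetic acid lactone by C7-alkylation and addition–elimination at C4. In one operation phenyl vinyl sulfone adds across C3/C6, CO2 and benzenesulfinic acid are expelled, and ring D appears with both C–C bonds made. Ring B is then added by SNAr and the macrocycle closed by McMurry coupling.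

Key step: step 7

Remark: the target has no stereocentre; the transient adducts 11 and 12 and the alkene 17 are expected as isomer mixtures that converge, so their SMILES carry no descriptors (11 and 12 are drawn as the regioisomer favoured by the C4 donor).

Step 1
Reactants: 1 3-hydroxy-4,5-dimethoxybenzaldehyde
Product: 2 3-benzyloxy-4,5-dimethoxybenzaldehyde
Conditions: BnBr, K2CO3, DMF, rt
Reagents that add atoms: benzyl bromide, BrCc1ccccc1
Why: Williamson etherification of the phenoxide with a benzylic bromide; the non-enolisable aldehyde is inert to K2CO3.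

Step 2
Reactants: 2 3-benzyloxy-4,5-dimethoxybenzaldehyde
Product: 3 (3-benzyloxy-4,5-dimethoxyphenyl)methanol
Conditions: NaBH4, MeOH, 0 °C
Reagents that add atoms: none
Why: Borohydride reduction of an aromatic aldehyde to the benzylic alcohol leaves all ethers untouched.

Step 3
Reactants: 3 (3-benzyloxy-4,5-dimethoxyphenyl)methanol
Product: 4 1-(benzyloxy)-5-(bromomethyl)-2,3-dimethoxybenzene
Conditions: PBr3, CH2Cl2, 0 °C
Reagents that add atoms: phosphorus tribromide, BrP(Br)Br
Why: SN2 bromination of a benzylic alcohol through its phosphite ester; aryl benzyl and methyl ethers tolerate PBr3 at 0 °C.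

Step 4
Reactants: 5 4-hydroxy-6-methyl-2H-pyran-2-one, 4 1-(benzyloxy)-5-(bromomethyl)-2,3-dimethoxybenzene
Product: 7 6-[2-(3-benzyloxy-4,5-dimethoxyphenyl)ethyl]-4-hydroxy-2H-pyran-2-one, via pyranone dianion 6 (not isolated)
Conditions: LiN(iPr)2 (2.3 equiv), THF–DMPU, −78 °C; then 4, −78 to −20 °C; aq. HCl
Reagents that add atoms: none
Why: Dianion alkylation of triacetic acid lactone: the amide base removes the 4-OH proton and then a vinylogous C7 methyl proton, and the more basic carbon terminus of the dianion should displace the benzylic bromide by SN2.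

Step 5
Reactants: 7 6-[2-(3-benzyloxy-4,5-dimethoxyphenyl)ethyl]-4-hydroxy-2H-pyran-2-one
Product: 8 6-[2-(3-benzyloxy-4,5-dimethoxyphenyl)ethyl]-2-oxo-2H-pyran-4-yl 4-methylbenzenesulfonate
Conditions: TsCl, Et3N, CH2Cl2, 0 °C to rt
Reagents that add atoms: p-toluenesulfonyl chloride, Cc1ccc(cc1)S(Cl)(=O)=O
Why: O-sulfonylation of the acidic vinylogous carboxylic acid at O4 is routine for 4-hydroxy-2-pyranones and makes C4 a vinylogous mixed-anhydride carbon.

Step 6
Reactants: 8 6-[2-(3-benzyloxy-4,5-dimethoxyphenyl)ethyl]-2-oxo-2H-pyran-4-yl 4-methylbenzenesulfonate, 1 3-hydroxy-4,5-dimethoxybenzaldehyde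
Product: 9 4-(5-formyl-2,3-dimethoxyphenoxy)-6-[2-(3-benzyloxy-4,5-dimethoxyphenyl)ethyl]-2H-pyran-2-one
Conditions: K2CO3, DMF, rt to 50 °C
Reagents that add atoms: none
Why: Addition–elimination (nucleophilic vinylic substitution) at C4 of a 2-pyranone bearing a leaving group is established for heteroatom nucleophiles including phenoxides; the tosylate leaves from the vinylogous acyl position and the aldehyde of 1 is a spectator.

Step 7
Reactants: 9 4-(5-formyl-2,3-dimethoxyphenoxy)-6-[2-(3-benzyloxy-4,5-dimethoxyphenyl)ethyl]-2H-pyran-2-one, 10 phenyl vinyl sulfone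
Product: 13 3-[3-[2-(3-benzyloxy-4,5-dimethoxyphenyl)ethyl]phenoxy]-4,5-dimethoxybenzaldehyde, via bridged lactone cycloadduct 11 (not isolated), via sulfonyl cyclohexadiene 12 (not isolated)
Conditions: 10 (5 equiv), 2,6-lutidine (2 equiv), BHT (cat.), 1,2-dichlorobenzene, 180 °C, sealed tube
Reagents that add atoms: none
Why: Thermal [4+2] cycloaddition of the pyranone diene (C3=C4–C5=C6) with the electron-poor alkene 10 should give the bridged lactone 11, cycloreversion expels CO2 to give dihydroarene 12, and loss of benzenesulfinic acid (eased by the aryloxy-stabilised cyclohexadienyl cation and the lutidine buffer) aromatises to 13. The closest known reaction type is the Diels–Alder/retro-Diels–Alder benzannulation of 2-pyranones with vinyl sulfones and other alkyne equivalents. Ring D is closed by intermolecular cycloaddition that forms the C3–C and C6–C bonds, the two alkene carbons completing the six-membered ring. The stereocentres of 11 and 12 are transient and are erased on aromatisation, so none needs control. The only selectivity required is the 1,3 placement of the ether oxygen and the alkyl arm, which C4 and C6 of 9 fix before the step; both orientations of 10 lead to the same arene because its two carbons end as unsubstituted CH. The C4 donor lowers diene reactivity, hence the high temperature, excess dienophile and radical inhibitor.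

Step 8
Reactants: 13 3-[3-[2-(3-benzyloxy-4,5-dimethoxyphenyl)ethyl]phenoxy]-4,5-dimethoxybenzaldehyde
Product: 14 3-[3-[2-(3-hydroxy-4,5-dimethoxyphenyl)ethyl]phenoxy]-4,5-dimethoxybenzaldehyde
Conditions: BCl3, pentamethylbenzene, CH2Cl2, −78 °C; MeOH quench
Reagents that add atoms: none
Why: Lewis-acid debenzylation with pentamethylbenzene as cation trap cleaves aryl benzyl ethers at −78 °C, where aryl methyl ethers, the diaryl ether and the aldehyde should remain intact.

Step 9
Reactants: 14 3-[3-[2-(3-hydroxy-4,5-dimethoxyphenyl)ethyl]phenoxy]-4,5-dimethoxybenzaldehyde, 15 4-fluorobenzaldehyde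
Product: 16 3-[3-[2-[3-(4-formylphenoxy)-4,5-dimethoxyphenyl]ethyl]phenoxy]-4,5-dimethoxybenzaldehyde
Conditions: K2CO3, DMF, 120 °C
Reagents that add atoms: none
Why: SNAr of the ring A phenoxide on 4-fluorobenzaldehyde, whose para-formyl group stabilises the Meisenheimer intermediate; the ring C aldehyde has no α-hydrogen and survives the base.

Step 10
Reactants: 16 3-[3-[2-[3-(4-formylphenoxy)-4,5-dimethoxyphenyl]ethyl]phenoxy]-4,5-dimethoxybenzaldehyde
Product: 17 macrocyclic stilbene, the 19-membered tetra-O-methyl ring with a CH=CH link between rings B and C (E/Z mixture expected)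
Conditions: TiCl4, Zn, pyridine, THF, reflux; slow addition of 16 (high dilution)
Reagents that add atoms: none
Why: Intramolecular McMurry reductive coupling of two aryl aldehydes on low-valent titanium under high dilution is an established macrocyclisation for bis(bibenzyl) ethers, and the alkene geometry is irrelevant because the next step saturates it.

Step 11
Reactants: 17 macrocyclic stilbene
Product: 18 tetra-O-methyl ether of the target (rings A and C each as 1,2-dimethoxy)
Conditions: H2 (1 atm), 10% Pd/C, EtOAc–EtOH, rt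
Reagents that add atoms: none
Why: Heterogeneous hydrogenation of the stilbene C=C; no benzyl ether, halide or carbonyl remains to interfere.

Step 12
Reactants: 18 tetra-O-methyl ether of the target
Product: 19 CNP0511668.0, the macrocyclic bis(bibenzyl) tetraphenol
Conditions: BBr3 (8 equiv), CH2Cl2, −78 °C to rt; H2O quench under argon
Reagents that add atoms: none
Why: BBr3 demethylation cleaves all four aryl methyl ethers through aryloxyborane intermediates with SN2 loss of bromomethane, while diaryl ethers and the bibenzyl bridges are inert.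

Compound list
1 | 3-hydroxy-4,5-dimethoxybenzaldehyde | COc1cc(C=O)cc(O)c1OC | starting material
2 | 3-benzyloxy-4,5-dimethoxybenzaldehyde | COc1cc(C=O)cc(OCc2ccccc2)c1OC | intermediate
3 | (3-benzyloxy-4,5-dimethoxyphenyl)methanol | COc1cc(CO)cc(OCc2ccccc2)c1OC | intermediate
4 | 1-(benzyloxy)-5-(bromomethyl)-2,3-dimethoxybenzene | COc1cc(CBr)cc(OCc2ccccc2)c1OC | intermediate
5 | 4-hydroxy-6-methyl-2H-pyran-2-one (triacetic acid lactone) | CC1=CC(O)=CC(=O)O1 | starting material
6 | dilithium O4,C7-dianion of 5 (not isolated) | [Li+].[Li+].[CH2-]C1=CC([O-])=CC(=O)O1 | intermediate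
7 | 6-[2-(3-benzyloxy-4,5-dimethoxyphenyl)ethyl]-4-hydroxy-2H-pyran-2-one | O=C1C=C(O)C=C(CCc2cc(OC)c(OC)c(OCc3ccccc3)c2)O1 | intermediate
8 | 6-[2-(3-benzyloxy-4,5-dimethoxyphenyl)ethyl]-2-oxo-2H-pyran-4-yl 4-methylbenzenesulfonate | Cc1ccc(cc1)S(=O)(=O)OC1=CC(=O)OC(CCc2cc(OC)c(OC)c(OCc3ccccc3)c2)=C1 | intermediate
9 | 4-(5-formyl-2,3-dimethoxyphenoxy)-6-[2-(3-benzyloxy-4,5-dimethoxyphenyl)ethyl]-2H-pyran-2-one | O=C1C=C(Oc2cc(C=O)cc(OC)c2OC)C=C(CCc2cc(OC)c(OC)c(OCc3ccccc3)c2)O1 | intermediate
10 | phenyl vinyl sulfone | C=CS(=O)(=O)c1ccccc1 | starting material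
11 | 7-(phenylsulfonyl)-2-oxabicyclo[2.2.2]oct-5-en-3-one with the 2-(3-benzyloxy-4,5-dimethoxyphenyl)ethyl group at C1 and the 5-formyl-2,3-dimethoxyphenoxy group at C5 (racemic endo/exo mixture, not isolated) | O=C1OC2(CCc3cc(OC)c(OC)c(OCc4ccccc4)c3)C=C(Oc3cc(C=O)cc(OC)c3OC)C1CC2S(=O)(=O)c1ccccc1 | intermediate
12 | 3-{[5-[2-(3-benzyloxy-4,5-dimethoxyphenyl)ethyl]-4-(phenylsulfonyl)cyclohexa-1,5-dien-1-yl]oxy}-4,5-dimethoxybenzaldehyde (racemic, not isolated) | O=Cc1cc(OC)c(OC)c(c1)OC1=CCC(S(=O)(=O)c2ccccc2)C(CCc2cc(OC)c(OC)c(OCc3ccccc3)c2)=C1 | intermediate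
13 | 3-[3-[2-(3-benzyloxy-4,5-dimethoxyphenyl)ethyl]phenoxy]-4,5-dimethoxybenzaldehyde | O=Cc1cc(OC)c(OC)c(c1)Oc1cccc(c1)CCc1cc(OC)c(OC)c(OCc2ccccc2)c1 | intermediate
14 | 3-[3-[2-(3-hydroxy-4,5-dimethoxyphenyl)ethyl]phenoxy]-4,5-dimethoxybenzaldehyde | O=Cc1cc(OC)c(OC)c(c1)Oc1cccc(c1)CCc1cc(OC)c(OC)c(O)c1 | intermediate
15 | 4-fluorobenzaldehyde | O=Cc1ccc(F)cc1 | starting material
16 | 3-[3-[2-[3-(4-formylphenoxy)-4,5-dimethoxyphenyl]ethyl]phenoxy]-4,5-dimethoxybenzaldehyde | O=Cc1cc(OC)c(OC)c(c1)Oc1cccc(c1)CCc1cc(OC)c(OC)c(Oc2ccc(C=O)cc2)c1 | intermediate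
17 | macrocyclic stilbene: 19-membered ring A–O–ring B–CH=CH–ring C–O–ring D–CH2CH2–ring A, rings A and C each 1,2-dimethoxy (E/Z mixture) | COc1cc2cc(c1OC)Oc1ccc(cc1)C=Cc1cc(OC)c(OC)c(c1)Oc1cccc(c1)CC2 | intermediate
18 | tetra-O-methyl ether of the target (the CH=CH of 17 reduced to CH2CH2) | COc1cc2cc(c1OC)Oc1ccc(cc1)CCc1cc(OC)c(OC)c(c1)Oc1cccc(c1)CC2 | intermediate
19 | CNP0511668.0, macrocyclic bis(bibenzyl) with catechol rings A and C, para-phenylene ring B and meta-phenylene ring D | Oc1cc2cc(c1O)Oc1ccc(cc1)CCc1cc(O)c(O)c(c1)Oc1cccc(c1)CC2 | target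

Total step count: 12. Longest linear sequence: 12 steps (1 to 19; compounds 5, 10 and 15 are purchased and 1 re-enters in step 6).

Steps most likely to fail

Step 7. The donor-substituted pyranone may cycloadd too slowly relative to thermal degradation, or the dihydroarene may undergo a second cycloaddition before sulfinic acid is lost. The fallback forms the ring C–O–ring D ether on a preformed benzene. Starting from aldehyde 2, Wittig olefination with (3-bromobenzyl)triphenylphosphonium bromide (KOtBu, THF) should give 1-(benzyloxy)-5-[2-(3-bromophenyl)ethenyl]-2,3-dimethoxybenzene F1. Diimide reduction (TsNHNH2, NaOAc, THF–H2O, reflux), which spares the aryl bromide and the benzyl ether, should give 1-(benzyloxy)-5-[2-(3-bromophenyl)ethyl]-2,3-dimethoxybenzene F2. Ullmann etherification of F2 with phenol 1 (CuI, N,N-dimethylglycine, Cs2CO3, dioxane, 100 °C) rejoins the route at 13.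

Step 10. Intermolecular carbonyl coupling to oligomers, or arrest at the pinacol stage, may outrun ring closure. The fallback closes the macrocycle at the ring A–O–ring B ether instead. Starting from 13, Wittig olefination with (4-bromobenzyl)triphenylphosphonium bromide (KOtBu, THF) should give the bromostilbene 1-(benzyloxy)-5-[2-[3-[5-[2-(4-bromophenyl)ethenyl]-2,3-dimethoxyphenoxy]phenyl]ethyl]-2,3-dimethoxybenzene F3. Diimide reduction should give the bibenzyl 1-(benzyloxy)-5-[2-[3-[5-[2-(4-bromophenyl)ethyl]-2,3-dimethoxyphenoxy]phenyl]ethyl]-2,3-dimethoxybenzene F4. BCl3/pentamethylbenzene debenzylation at −78 °C should give the bromophenol 5-[2-[3-[5-[2-(4-bromophenyl)ethyl]-2,3-dimethoxyphenoxy]phenyl]ethyl]-2,3-dimethoxyphenol F5. Intramolecular Ullmann etherification (CuI, N,N-dimethylglycine, Cs2CO3, dioxane, 100 °C, high dilution) rejoins the route at 18.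

Step 6. The phenoxide may attack sulfur (tosyl transfer that regenerates 7) or the lactone carbonyl (ring opening) instead of C4. The fallback removes the sulfur electrophile. Starting from 7, Bu4NBr/P2O5 in toluene at 100 °C should give 4-bromo-6-[2-(3-benzyloxy-4,5-dimethoxyphenyl)ethyl]-2H-pyran-2-one F6. Displacement of bromide by 1 (K2CO3, MeCN, reflux), the established route to 4-aryloxy-2-pyranones, rejoins the route at 9.

Further compounds
F1 | step 7 | 1-(benzyloxy)-5-[2-(3-bromophenyl)ethenyl]-2,3-dimethoxybenzene (E/Z mixture) | COc1cc(C=Cc2cccc(Br)c2)cc(OCc2ccccc2)c1OC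
F2 | step 7 | 1-(benzyloxy)-5-[2-(3-bromophenyl)ethyl]-2,3-dimethoxybenzene | COc1cc(CCc2cccc(Br)c2)cc(OCc2ccccc2)c1OC
F3 | step 10 | 1-(benzyloxy)-5-[2-[3-[5-[2-(4-bromophenyl)ethenyl]-2,3-dimethoxyphenoxy]phenyl]ethyl]-2,3-dimethoxybenzene (E/Z mixture) | Brc1ccc(cc1)C=Cc1cc(OC)c(OC)c(c1)Oc1cccc(c1)CCc1cc(OC)c(OC)c(OCc2ccccc2)c1
F4 | step 10 | 1-(benzyloxy)-5-[2-[3-[5-[2-(4-bromophenyl)ethyl]-2,3-dimethoxyphenoxy]phenyl]ethyl]-2,3-dimethoxybenzene | Brc1ccc(cc1)CCc1cc(OC)c(OC)c(c1)Oc1cccc(c1)CCc1cc(OC)c(OC)c(OCc2ccccc2)c1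
F5 | step 10 | 5-[2-[3-[5-[2-(4-bromophenyl)ethyl]-2,3-dimethoxyphenoxy]phenyl]ethyl]-2,3-dimethoxyphenol | Brc1ccc(cc1)CCc1cc(OC)c(OC)c(c1)Oc1cccc(c1)CCc1cc(OC)c(OC)c(O)c1
F6 | step 6 | 4-bromo-6-[2-(3-benzyloxy-4,5-dimethoxyphenyl)ethyl]-2H-pyran-2-one | O=C1C=C(Br)C=C(CCc2cc(OC)c(OC)c(OCc3ccccc3)c2)O1
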